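## Plan

Labels: the upper flavan has rings A (benzo), C (pyran) and B (catechol). The lower flavan has rings D (benzo), F (pyran) and E (catechol). The two units are joined C6' (ring B) to C6 (ring D).
Cuts, in retrosynthetic order: all O-benzyl bonds and a C8-Br cap on ring D; O1-C2 of ring C; C1'-C2' and C5'-C6' of ring B (retro-[4+2]); the acyl bond from C2 to the alkyne carbon that becomes C1'; C4-C4a beside ring A; C6-C(sp) on ring D.
Enabling feature: on ring B the two carbon substituents are neighbours (C2 of ring C on C1', C6 of ring D on C6'). The two oxygens are neighbours on the far edge (C3', C4'), and C2' and C5' carry only H. C1'/C6' can therefore be the two carbons of an aryl ynone, and C2'-C3'-C4'-C5' a symmetric 2,3-bis(silyloxy)buta-1,3-diene.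
Forward order: rings D, F and E come intact from (+)-catechin, with C8 capped by Br and C6 ethynylated. Ring A comes from 3,5-bis(benzyloxy)phenol and gains C4-C3-C2 from methyl (S)-glycidate. Acetylide acylation joins the halves, ring B arises by cycloaddition and aromatisation, and ring C closes last.
Stereochemistry: lower C2 and C3 are bought with (+)-catechin and upper C3 with methyl (S)-glycidate. Upper C2 is set in the ring C closure, trans to the C3 benzyloxy group.

Key step: step 14

Assumption: the target string defines no axial chirality, so the C6'-C6 axis (flanked by C5-OH, C7-OH and C2) is taken to equilibrate in the free polyphenol; protected intermediates from 22 onward may be slowly interconverting rotamers and are carried on as such.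

## Route

Step 1
Reactants: 1 3,5-bis(benzyloxy)phenol
Product: 2 3,5-bis(benzyloxy)-2-iodophenol
Conditions: NIS (1.0 equiv), CH2Cl2, -20 to 0 °C, dark
Reagents that add atoms: N-iodosuccinimide, O=C1CCC(=O)N1I
Why: Electrophilic aromatic iodination, in which the free hydroxyl is the strongest activator and the two equivalent positions ortho to it (each para to a benzyloxy group) are less crowded than C4 between the two benzyloxy groups, so mono-iodination at C2 should dominate.

Step 2
Reactants: 2 3,5-bis(benzyloxy)-2-iodophenol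
Product: 3 1,5-bis(benzyloxy)-2-iodo-3-(methoxymethoxy)benzene
Conditions: MOMCl, iPr2NEt, CH2Cl2, 0 °C to rt
Reagents that add atoms: chloromethyl methyl ether, COCCl
Why: Standard acetal protection of a phenol (O-alkylation with an alpha-chloro ether) marks the one oxygen that later becomes O1 of ring C and makes it acid-releasable beside benzyl ethers.

Step 3
Reactants: 3 1,5-bis(benzyloxy)-2-iodo-3-(methoxymethoxy)benzene; 4 methyl (S)-glycidate
Product: 6 methyl (2S)-3-[2,4-bis(benzyloxy)-6-(methoxymethoxy)phenyl]-2-hydroxypropanoate, via aryl Grignard reagent 5 (not isolated)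
Conditions: iPrMgCl·LiCl (1.1 equiv), THF, 0 °C to rt; CuI (15 mol%), -30 °C; 4, -30 to 0 °C; aq. NH4Cl
Reagents that add atoms: none
Why: Iodine-magnesium exchange followed by copper-catalysed SN2 opening of the epoxide at its unsubstituted carbon forms C4-C4a without touching the stereocentre, so the (S) configuration of 4 becomes C3, and the di-ortho-substituted aryl nucleophile is too hindered to attack the ester at this temperature.

Step 4
Reactants: 6 methyl (2S)-3-[2,4-bis(benzyloxy)-6-(methoxymethoxy)phenyl]-2-hydroxypropanoate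
Product: 7 methyl (2S)-2-(benzyloxy)-3-[2,4-bis(benzyloxy)-6-(methoxymethoxy)phenyl]propanoate
Conditions: BnBr, Ag2O, 4 Å MS, CH2Cl2, rt, dark
Reagents that add atoms: benzyl bromide, BrCc1ccccc1
Why: Silver-oxide-promoted Williamson-type benzylation needs no free alkoxide or enolate, so the alpha-hydroxy ester should be etherified without racemisation and with the MOM group intact.

Step 5
Reactants: 7 methyl (2S)-2-(benzyloxy)-3-[2,4-bis(benzyloxy)-6-(methoxymethoxy)phenyl]propanoate
Product: 8 (2S)-2-(benzyloxy)-3-[2,4-bis(benzyloxy)-6-(methoxymethoxy)phenyl]-N-methoxy-N-methylpropanamide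
Conditions: MeNHOMe·HCl, iPrMgCl, THF, -20 to 0 °C
Reagents that add atoms: N,O-dimethylhydroxylamine hydrochloride, CNOC.Cl
Why: Aminolysis of the ester by the chloromagnesium amide of N,O-dimethylhydroxylamine is fast below 0 °C, a temperature at which the alpha-benzyloxy stereocentre should not be enolised.

Step 6
Reactants: 9 (+)-catechin
Product: 10 5,7,3',4'-tetra-O-benzyl-(+)-catechin
Conditions: BnBr (4.5 equiv), K2CO3, DMF, 0 °C to rt, Ar
Reagents that add atoms: benzyl bromide, BrCc1ccccc1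
Why: Williamson etherification with a weak base alkylates only the four phenols, and working under argon at or below room temperature avoids the base-induced C2 epimerisation of free catechin.

Step 7
Reactants: 10 5,7,3',4'-tetra-O-benzyl-(+)-catechin
Product: 11 3,5,7,3',4'-penta-O-benzyl-(+)-catechin
Conditions: NaH, BnBr, DMF, 0 °C to rt
Reagents that add atoms: benzyl bromide, BrCc1ccccc1
Why: Williamson etherification of the remaining secondary alcohol through its sodium alkoxide is safe for C2 because all phenols are capped and no quinone methide can form.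

Step 8
Reactants: 11 3,5,7,3',4'-penta-O-benzyl-(+)-catechin
Product: 12 8-bromo-3,5,7,3',4'-penta-O-benzyl-(+)-catechin
Conditions: NBS (1.0 equiv), CH2Cl2, -78 to 0 °C
Reagents that add atoms: N-bromosuccinimide, O=C1CCC(=O)N1Br
Why: Electrophilic aromatic bromination of 5,7-di-O-benzyl flavan-3-ols takes place at C8, the more nucleophilic and more open position of ring D, so one equivalent of NBS at low temperature should cap C8 only.

Step 9
Reactants: 12 8-bromo-3,5,7,3',4'-penta-O-benzyl-(+)-catechin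
Product: 13 8-bromo-6-iodo-3,5,7,3',4'-penta-O-benzyl-(+)-catechin
Conditions: NIS (1.2 equiv), CF3CO2H (10 mol%), MeCN/CH2Cl2, 0 °C to rt, dark
Reagents that add atoms: N-iodosuccinimide, O=C1CCC(=O)N1I
Why: Acid-activated electrophilic iodination should go to C6, the only free position of the triply oxygen-activated ring D, which stays more nucleophilic than ring E despite the bromine.

Step 10
Reactants: 13 8-bromo-6-iodo-3,5,7,3',4'-penta-O-benzyl-(+)-catechin; 14 ethynyltrimethylsilane
Product: 15 8-bromo-6-[(trimethylsilyl)ethynyl]-3,5,7,3',4'-penta-O-benzyl-(+)-catechin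
Conditions: PdCl2(PPh3)2 (5 mol%), CuI (10 mol%), Et3N/THF, 60 °C
Reagents that add atoms: none
Why: In this Sonogashira coupling oxidative addition into the C6-I bond is much faster than into the hindered, electron-rich C8-Br bond, and the slim alkyne partner tolerates the two flanking benzyloxy groups.

Step 11
Reactants: 15 8-bromo-6-[(trimethylsilyl)ethynyl]-3,5,7,3',4'-penta-O-benzyl-(+)-catechin
Product: 16 8-bromo-6-ethynyl-3,5,7,3',4'-penta-O-benzyl-(+)-catechin
Conditions: K2CO3 (0.2 equiv), MeOH/THF, rt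
Reagents that add atoms: none
Why: Carbonate-catalysed methanolysis of the alkynylsilane (protodesilylation) frees the terminal alkyne and touches nothing else in the molecule.

Step 12
Reactants: 17 butane-2,3-dione
Product: 18 2,3-bis(tert-butyldimethylsilyloxy)buta-1,3-diene
Conditions: TBSOTf (2.2 equiv), Et3N (3 equiv), CH2Cl2, 0 °C to rt
Reagents that add atoms: tert-butyldimethylsilyl triflate, CC(C)(C)[Si](C)(C)OS(=O)(=O)C(F)(F)F
Why: Double soft enolisation and O-silylation of the 1,2-diketone with a silyl triflate and an amine gives the symmetric bis(silyl enol ether) diene directly.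

Step 13
Reactants: 16 8-bromo-6-ethynyl-3,5,7,3',4'-penta-O-benzyl-(+)-catechin; 8 (2S)-2-(benzyloxy)-3-[2,4-bis(benzyloxy)-6-(methoxymethoxy)phenyl]-N-methoxy-N-methylpropanamide
Product: 20 (4S)-4-(benzyloxy)-5-[2,4-bis(benzyloxy)-6-(methoxymethoxy)phenyl]-1-[8-bromo-3,5,7,3',4'-penta-O-benzyl-(+)-catechin-6-yl]pent-1-yn-3-one, via lithium acetylide 19 (not isolated)
Conditions: LiHMDS (1.05 equiv), THF, -78 °C; 8, -78 to -10 °C; cold aq. NH4Cl
Reagents that add atoms: none
Why: In this Weinreb ketone synthesis the amide base deprotonates the alkyne without halogen-metal exchange at C8-Br, the chelated tetrahedral adduct prevents a second addition, and the cold quench limits conjugate addition of the released amine and enolisation at C3.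

Step 14
Reactants: 20 (4S)-4-(benzyloxy)-5-[2,4-bis(benzyloxy)-6-(methoxymethoxy)phenyl]-1-[8-bromo-3,5,7,3',4'-penta-O-benzyl-(+)-catechin-6-yl]pent-1-yn-3-one; 18 2,3-bis(tert-butyldimethylsilyloxy)buta-1,3-diene
Product: 22 (2S)-2-(benzyloxy)-3-[2,4-bis(benzyloxy)-6-(methoxymethoxy)phenyl]-1-{4,5-bis(tert-butyldimethylsilyloxy)-2-[8-bromo-3,5,7,3',4'-penta-O-benzyl-(+)-catechin-6-yl]phenyl}propan-1-one, via cyclohexa-1,4-diene adduct 21 (not isolated)
Conditions: 18 (3 equiv), BHT (5 mol%), toluene (1 M), 130 °C, sealed tube; excess 18 stripped at 0.1 mbar; DDQ (1.05 equiv), toluene, 0 °C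
Reagents that add atoms: none
Why: The ynone carbonyl lowers the alkyne LUMO and the two silyloxy groups raise the diene HOMO, so 18 in its s-cis form should add suprafacially across the triple bond in a concerted, normal-demand [4+2] cycloaddition that forms C1'-C2' and C5'-C6' and gives cyclohexa-1,4-diene 21. DDQ then abstracts hydride from one of the doubly allylic CH2 groups, and loss of the neighbouring proton aromatises 21 to the catechol bis(silyl ether) 22. The closest known reaction type is the Diels-Alder addition of 2,3-dioxygenated buta-1,3-dienes to acetylenic ketones and esters followed by quinone dehydrogenation, a sequence also used to reach crowded biaryls from aryl alkynes. Ring B closes as a six-membered carbocycle in an intermolecular two-bond closure, so the tri-ortho-substituted C6'-C6 bond never has to be forged between two arenes because it already exists as the open aryl-alkyne bond. No stereocentre is created, and the (S) centre beside the carbonyl only has to survive, which heating without acid or base and with a radical inhibitor should allow. Regioselectivity does not arise because 18 is symmetric, site selectivity follows from the ynone being the only electron-poor pi bond (the C8 bromine tempers the donor push of ring D), and one equivalent of DDQ at 0 °C should dehydrogenate 21 well before it touches the flavan C4-H bonds, the ring A benzylic CH2 or the benzyl ethers.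

Step 15
Reactants: 22 (2S)-2-(benzyloxy)-3-[2,4-bis(benzyloxy)-6-(methoxymethoxy)phenyl]-1-{4,5-bis(tert-butyldimethylsilyloxy)-2-[8-bromo-3,5,7,3',4'-penta-O-benzyl-(+)-catechin-6-yl]phenyl}propan-1-one
Product: 23 (1S,2S)-2-(benzyloxy)-3-[2,4-bis(benzyloxy)-6-(methoxymethoxy)phenyl]-1-{4,5-bis(tert-butyldimethylsilyloxy)-2-[8-bromo-3,5,7,3',4'-penta-O-benzyl-(+)-catechin-6-yl]phenyl}propan-1-ol (major epimer drawn)
Conditions: NaBH4, THF/MeOH 4:1, -10 °C
Reagents that add atoms: none
Why: Borohydride reduction of the aryl ketone under non-chelating conditions should follow the polar Felkin-Anh model (hydride anti to the C3 benzyloxy group) and favour the syn (1S,2S) alcohol, although this centre is not critical because both epimers ionise to the same cation in step 17.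

Step 16
Reactants: 23 (1S,2S)-2-(benzyloxy)-3-[2,4-bis(benzyloxy)-6-(methoxymethoxy)phenyl]-1-{4,5-bis(tert-butyldimethylsilyloxy)-2-[8-bromo-3,5,7,3',4'-penta-O-benzyl-(+)-catechin-6-yl]phenyl}propan-1-ol
Product: 25 (1S,2S)-2-(benzyloxy)-3-[2,4-bis(benzyloxy)-6-(methoxymethoxy)phenyl]-1-{4,5-bis(benzyloxy)-2-[8-bromo-3,5,7,3',4'-penta-O-benzyl-(+)-catechin-6-yl]phenyl}propan-1-ol, via free catechol 24 (not isolated)
Conditions: TBAF (2.2 equiv), THF, 0 °C; BnBr (3 equiv), rt
Reagents that add atoms: benzyl bromide, BrCc1ccccc1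
Why: Fluoride cleaves the two aryl silyl ethers to the ammonium catecholate, which is benzylated in situ (Williamson etherification) while the far less acidic secondary alcohol stays free, and placing the swap after the reduction means no enolisable ketone meets the basic medium.

Step 17
Reactants: 25 (1S,2S)-2-(benzyloxy)-3-[2,4-bis(benzyloxy)-6-(methoxymethoxy)phenyl]-1-{4,5-bis(benzyloxy)-2-[8-bromo-3,5,7,3',4'-penta-O-benzyl-(+)-catechin-6-yl]phenyl}propan-1-ol
Product: 27 protected target with ten benzyl ethers and a C8-Br cap on ring D, via free ring A phenol 26 (not isolated)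
Conditions: HCl (1.25 M in MeOH)/THF 1:1, 0.01 M in 25, 40 °C
Reagents that add atoms: none
Why: Methanolic acid removes the MOM acetal and ionises the carbinol to a benzylic cation stabilised by the para 4'-benzyloxy group, which the freed ring A phenol captures through a six-membered chair-like transition state with the bulky C2 aryl group and the C3 benzyloxy group both pseudo-equatorial, so the fixed (S)-C3 centre should impose the 2,3-trans (2R,3S) arrangement from either carbinol epimer (acid-catalysed deprotection-cyclisation of 1,3-diarylpropane-1,2-diol derivatives to flavan-3-ols).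

Step 18
Reactants: 27 protected target with ten benzyl ethers and a C8-Br cap on ring D
Product: 28 CNP0125771.1
Conditions: H2 (1 atm), Pd(OH)2/C, THF/MeOH/H2O, rt; filtration under Ar
Reagents that add atoms: none
Why: Catalytic hydrogenolysis should remove the ten benzyl ethers and reduce the C8-Br cap in one operation under mild conditions that leave the four stereocentres and the flavan C2-O1 bonds intact.

## Compound list

1 | 3,5-bis(benzyloxy)phenol | Oc1cc(OCc2ccccc2)cc(OCc2ccccc2)c1 | starting material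
2 | 3,5-bis(benzyloxy)-2-iodophenol | Oc1cc(OCc2ccccc2)cc(OCc2ccccc2)c1I | intermediate
3 | 1,5-bis(benzyloxy)-2-iodo-3-(methoxymethoxy)benzene | COCOc1cc(OCc2ccccc2)cc(OCc2ccccc2)c1I | intermediate
4 | methyl (S)-glycidate | COC(=O)[C@@H]1CO1 | starting material
5 | [2,4-bis(benzyloxy)-6-(methoxymethoxy)phenyl]magnesium chloride | COCOc1cc(OCc2ccccc2)cc(OCc2ccccc2)c1[Mg]Cl | intermediate
6 | methyl (2S)-3-[2,4-bis(benzyloxy)-6-(methoxymethoxy)phenyl]-2-hydroxypropanoate | COC(=O)[C@@H](O)Cc1c(OCOC)cc(OCc2ccccc2)cc1OCc1ccccc1 | intermediate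
7 | methyl (2S)-2-(benzyloxy)-3-[2,4-bis(benzyloxy)-6-(methoxymethoxy)phenyl]propanoate | COC(=O)[C@@H](OCc1ccccc1)Cc1c(OCOC)cc(OCc2ccccc2)cc1OCc1ccccc1 | intermediate
8 | (2S)-2-(benzyloxy)-3-[2,4-bis(benzyloxy)-6-(methoxymethoxy)phenyl]-N-methoxy-N-methylpropanamide | CON(C)C(=O)[C@@H](OCc1ccccc1)Cc1c(OCOC)cc(OCc2ccccc2)cc1OCc1ccccc1 | intermediate
9 | (+)-catechin [(2R,3S)-2-(3,4-dihydroxyphenyl)chromane-3,5,7-triol] | Oc1cc(O)c2c(c1)O[C@H](c1ccc(O)c(O)c1)[C@@H](O)C2 | starting material
10 | 5,7,3',4'-tetra-O-benzyl-(+)-catechin | c1c(OCc4ccccc4)cc3c(c1OCc4ccccc4)C[C@H](O)[C@@H](c4ccc(OCc5ccccc5)c(OCc5ccccc5)c4)O3 | intermediate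
11 | 3,5,7,3',4'-penta-O-benzyl-(+)-catechin | c1c(OCc4ccccc4)cc3c(c1OCc4ccccc4)C[C@H](OCc4ccccc4)[C@@H](c4ccc(OCc5ccccc5)c(OCc5ccccc5)c4)O3 | intermediate
12 | 8-bromo-3,5,7,3',4'-penta-O-benzyl-(+)-catechin | c1c(OCc4ccccc4)c(Br)c3c(c1OCc4ccccc4)C[C@H](OCc4ccccc4)[C@@H](c4ccc(OCc5ccccc5)c(OCc5ccccc5)c4)O3 | intermediate
13 | 8-bromo-6-iodo-3,5,7,3',4'-penta-O-benzyl-(+)-catechin | Ic1c(OCc4ccccc4)c(Br)c3c(c1OCc4ccccc4)C[C@H](OCc4ccccc4)[C@@H](c4ccc(OCc5ccccc5)c(OCc5ccccc5)c4)O3 | intermediate
14 | ethynyltrimethylsilane | C#C[Si](C)(C)C | starting material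
15 | 8-bromo-6-[(trimethylsilyl)ethynyl]-3,5,7,3',4'-penta-O-benzyl-(+)-catechin | C[Si](C)(C)C#Cc1c(OCc4ccccc4)c(Br)c3c(c1OCc4ccccc4)C[C@H](OCc4ccccc4)[C@@H](c4ccc(OCc5ccccc5)c(OCc5ccccc5)c4)O3 | intermediate
16 | 8-bromo-6-ethynyl-3,5,7,3',4'-penta-O-benzyl-(+)-catechin | C#Cc1c(OCc4ccccc4)c(Br)c3c(c1OCc4ccccc4)C[C@H](OCc4ccccc4)[C@@H](c4ccc(OCc5ccccc5)c(OCc5ccccc5)c4)O3 | intermediate
17 | butane-2,3-dione | CC(=O)C(C)=O | starting material
18 | 2,3-bis(tert-butyldimethylsilyloxy)buta-1,3-diene | C=C(O[Si](C)(C)C(C)(C)C)C(=C)O[Si](C)(C)C(C)(C)C | intermediate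
19 | lithium acetylide of 16 | [Li]C#Cc1c(OCc4ccccc4)c(Br)c3c(c1OCc4ccccc4)C[C@H](OCc4ccccc4)[C@@H](c4ccc(OCc5ccccc5)c(OCc5ccccc5)c4)O3 | intermediate
20 | ynone, (4S)-4-(benzyloxy)-5-[2,4-bis(benzyloxy)-6-(methoxymethoxy)phenyl]-1-[8-bromo-3,5,7,3',4'-penta-O-benzyl-(+)-catechin-6-yl]pent-1-yn-3-one | O=C(C#Cc1c(OCc4ccccc4)c(Br)c3c(c1OCc4ccccc4)C[C@H](OCc4ccccc4)[C@@H](c4ccc(OCc5ccccc5)c(OCc5ccccc5)c4)O3)[C@@H](OCc1ccccc1)Cc1c(OCOC)cc(OCc2ccccc2)cc1OCc1ccccc1 | intermediate
21 | Diels-Alder adduct, as 22 but with a 4,5-bis(silyloxy)-2-arylcyclohexa-1,4-dien-1-yl ring in place of ring B | O=C(C1=C(c2c(OCc4ccccc4)c(Br)c3c(c2OCc4ccccc4)C[C@H](OCc4ccccc4)[C@@H](c4ccc(OCc5ccccc5)c(OCc5ccccc5)c4)O3)CC(O[Si](C)(C)C(C)(C)C)=C(O[Si](C)(C)C(C)(C)C)C1)[C@@H](OCc1ccccc1)Cc1c(OCOC)cc(OCc2ccccc2)cc1OCc1ccccc1 | intermediate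
22 | biaryl ketone, (2S)-2-(benzyloxy)-3-[2,4-bis(benzyloxy)-6-(methoxymethoxy)phenyl]-1-{4,5-bis(tert-butyldimethylsilyloxy)-2-[8-bromo-3,5,7,3',4'-penta-O-benzyl-(+)-catechin-6-yl]phenyl}propan-1-one | O=C(c1cc(O[Si](C)(C)C(C)(C)C)c(O[Si](C)(C)C(C)(C)C)cc1-c1c(OCc4ccccc4)c(Br)c3c(c1OCc4ccccc4)C[C@H](OCc4ccccc4)[C@@H](c4ccc(OCc5ccccc5)c(OCc5ccccc5)c4)O3)[C@@H](OCc1ccccc1)Cc1c(OCOC)cc(OCc2ccccc2)cc1OCc1ccccc1 | intermediate
23 | (1S,2S)-alcohol from 22, ring B as bis(TBS ether); (1S) epimer drawn, minor (1R) epimer carried along | O[C@@H](c1cc(O[Si](C)(C)C(C)(C)C)c(O[Si](C)(C)C(C)(C)C)cc1-c1c(OCc4ccccc4)c(Br)c3c(c1OCc4ccccc4)C[C@H](OCc4ccccc4)[C@@H](c4ccc(OCc5ccccc5)c(OCc5ccccc5)c4)O3)[C@@H](OCc1ccccc1)Cc1c(OCOC)cc(OCc2ccccc2)cc1OCc1ccccc1 | intermediate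
24 | (1S,2S)-alcohol with ring B as free catechol | O[C@@H](c1cc(O)c(O)cc1-c1c(OCc4ccccc4)c(Br)c3c(c1OCc4ccccc4)C[C@H](OCc4ccccc4)[C@@H](c4ccc(OCc5ccccc5)c(OCc5ccccc5)c4)O3)[C@@H](OCc1ccccc1)Cc1c(OCOC)cc(OCc2ccccc2)cc1OCc1ccccc1 | intermediate
25 | (1S,2S)-alcohol with ring B as bis(benzyl ether), ring A still MOM-protected | O[C@@H](c1cc(OCc6ccccc6)c(OCc6ccccc6)cc1-c1c(OCc4ccccc4)c(Br)c3c(c1OCc4ccccc4)C[C@H](OCc4ccccc4)[C@@H](c4ccc(OCc5ccccc5)c(OCc5ccccc5)c4)O3)[C@@H](OCc1ccccc1)Cc1c(OCOC)cc(OCc2ccccc2)cc1OCc1ccccc1 | intermediate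
26 | (1S,2S)-alcohol as 25 with the ring A phenol free | O[C@@H](c1cc(OCc6ccccc6)c(OCc6ccccc6)cc1-c1c(OCc4ccccc4)c(Br)c3c(c1OCc4ccccc4)C[C@H](OCc4ccccc4)[C@@H](c4ccc(OCc5ccccc5)c(OCc5ccccc5)c4)O3)[C@@H](OCc1ccccc1)Cc1c(O)cc(OCc2ccccc2)cc1OCc1ccccc1 | intermediate
27 | protected target with ten benzyl ethers and a C8-Br cap on ring D, both units (2R,3S) | C(c1ccccc1)Oc1cc(OCc6ccccc6)c2c(c1)O[C@H](c1cc(OCc6ccccc6)c(OCc6ccccc6)cc1-c1c(OCc4ccccc4)c(Br)c3c(c1OCc4ccccc4)C[C@H](OCc4ccccc4)[C@@H](c4ccc(OCc5ccccc5)c(OCc5ccccc5)c4)O3)[C@@H](OCc1ccccc1)C2 | intermediate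
28 | CNP0125771.1, both units (2R,3S) | Oc1cc(O)c2c(c1)O[C@H](c1cc(O)c(O)cc1-c1c(O)cc3c(c1O)C[C@H](O)[C@@H](c1ccc(O)c(O)c1)O3)[C@@H](O)C2 | target

## Step count and risks

Total steps: 18. The longest linear sequence is 12 steps, from 9 through steps 6 to 11 and 13 to 18.

**Step 14.**
- What may go wrong: the cycloaddition may be too slow, because ring D feeds electron density into the ynone and its two ortho benzyloxy groups shield the alkyne carbon. Long heating could then bring enolisation at C3, decay of the diene, or oxidation beyond the cyclohexadiene in the DDQ stage.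
- Fallback (sets out from 8 and 13, returns at 25): ring B is taken as a ready-made arene and the C6'-C6 bond is formed by cross-coupling.
- Commercial 4,5-dibromocatechol is benzylated (BnBr, K2CO3, DMF) to 1,2-bis(benzyloxy)-4,5-dibromobenzene F1.
- A single bromine-magnesium exchange (iPrMgCl·LiCl, THF, -15 °C) gives [4,5-bis(benzyloxy)-2-bromophenyl]magnesium chloride F2. This is acylated by 8 to the 2-bromoaryl ketone F3.
- Iodide 13 undergoes selective iodine-magnesium exchange to the ring D arylmagnesium chloride F4, which ZnCl2 converts to the ring D arylzinc chloride F5.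
- A base-free Negishi coupling of F5 with F3 (Pd2(dba)3, RuPhos, THF, 60 °C) gives the bis-benzyl biaryl ketone F6. NaBH4 reduction of F6 gives 25.

**Step 17.**
- What may go wrong: facial selectivity in the capture of the cation may be poor. The cation may also be lost by a 1,2-hydride shift from C3, by attack of a ring D benzyloxy oxygen with debenzylation, or by intermolecular arylation.
- Fallback (sets out from 25, returns at 27): the closure is changed from ionisation to a stereospecific displacement. The syn epimer of 25 is separated.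
- The aryl MOM ether is exchanged under buffered, non-ionising conditions (TMSOTf, 2,2'-bipyridyl, CH2Cl2, 0 °C) to give the bis(trimethylsilyl) ether F7. Water cleaves F7 to phenol 26, which is now isolated.
- An intramolecular Mitsunobu etherification (PPh3, DIAD, toluene, 0 °C) then displaces the activated (1S) carbinol with inversion. This gives the (2R,3S)-trans flavan 27.

**Step 9.**
- What may go wrong: iodination at the crowded C6 between two benzyloxy groups may be sluggish. Attack on ring E or ipso exchange of the C8 bromine may compete.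
- Fallback (sets out from 12, returns at 16): the alkyne carbons are brought in one at a time through a carbonyl instead of by halogenation and coupling.
- Vilsmeier-Haack formylation of 12 (POCl3, DMF, 0 to 70 °C, then aq. NaOAc) at the only free ring D position gives 8-bromo-3,5,7,3',4'-penta-O-benzyl-(+)-catechin-6-carbaldehyde F8.
- Ohira-Bestmann homologation of F8 (dimethyl (1-diazo-2-oxopropyl)phosphonate, K2CO3, MeOH/THF, rt) gives alkyne 16 directly.

## Further compounds

F1 | step 14 | 1,2-bis(benzyloxy)-4,5-dibromobenzene | Brc1cc(OCc2ccccc2)c(OCc2ccccc2)cc1Br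
F2 | step 14 | [4,5-bis(benzyloxy)-2-bromophenyl]magnesium chloride | Cl[Mg]c1cc(OCc2ccccc2)c(OCc2ccccc2)cc1Br
F3 | step 14 | (2S)-2-(benzyloxy)-1-[4,5-bis(benzyloxy)-2-bromophenyl]-3-[2,4-bis(benzyloxy)-6-(methoxymethoxy)phenyl]propan-1-one | O=C(c1cc(OCc2ccccc2)c(OCc2ccccc2)cc1Br)[C@@H](OCc1ccccc1)Cc1c(OCOC)cc(OCc2ccccc2)cc1OCc1ccccc1
F4 | step 14 | [8-bromo-3,5,7,3',4'-penta-O-benzyl-(+)-catechin-6-yl]magnesium chloride | Cl[Mg]c1c(OCc4ccccc4)c(Br)c3c(c1OCc4ccccc4)C[C@H](OCc4ccccc4)[C@@H](c4ccc(OCc5ccccc5)c(OCc5ccccc5)c4)O3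
F5 | step 14 | [8-bromo-3,5,7,3',4'-penta-O-benzyl-(+)-catechin-6-yl]zinc chloride | Cl[Zn]c1c(OCc4ccccc4)c(Br)c3c(c1OCc4ccccc4)C[C@H](OCc4ccccc4)[C@@H](c4ccc(OCc5ccccc5)c(OCc5ccccc5)c4)O3
F6 | step 14 | (2S)-2-(benzyloxy)-3-[2,4-bis(benzyloxy)-6-(methoxymethoxy)phenyl]-1-{4,5-bis(benzyloxy)-2-[8-bromo-3,5,7,3',4'-penta-O-benzyl-(+)-catechin-6-yl]phenyl}propan-1-one | O=C(c1cc(OCc6ccccc6)c(OCc6ccccc6)cc1-c1c(OCc4ccccc4)c(Br)c3c(c1OCc4ccccc4)C[C@H](OCc4ccccc4)[C@@H](c4ccc(OCc5ccccc5)c(OCc5ccccc5)c4)O3)[C@@H](OCc1ccccc1)Cc1c(OCOC)cc(OCc2ccccc2)cc1OCc1ccccc1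
F7 | step 17 | bis(trimethylsilyl) ether of 26 (carbinol oxygen and ring A phenol oxygen silylated) | C[Si](C)(C)O[C@@H](c1cc(OCc6ccccc6)c(OCc6ccccc6)cc1-c1c(OCc4ccccc4)c(Br)c3c(c1OCc4ccccc4)C[C@H](OCc4ccccc4)[C@@H](c4ccc(OCc5ccccc5)c(OCc5ccccc5)c4)O3)[C@@H](OCc1ccccc1)Cc1c(O[Si](C)(C)C)cc(OCc2ccccc2)cc1OCc1ccccc1
F8 | step 9 | 8-bromo-3,5,7,3',4'-penta-O-benzyl-(+)-catechin-6-carbaldehyde | O=Cc1c(OCc4ccccc4)c(Br)c3c(c1OCc4ccccc4)C[C@H](OCc4ccccc4)[C@@H](c4ccc(OCc5ccccc5)c(OCc5ccccc5)c4)O3
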